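The numbers in the tables stem from a simulated flask with constants of no real substance.

Late in a run the share of L moves by what is still being made, so I read the last stretch of each run and ask which ratio each new flask makes.

| setting | teal | blue | alder | elm |
|---|---|---|---|---|
| E | 0.46 M | 0.46 M | 0.46 M | 0.46 M |
| D | 1 equiv | 1 equiv | 1.00 equiv | 1.00 equiv |
| Q | 0.12 M | 0.26 M | 0.200 M | 0.0920 M |
| J | 0.5 mol% | 0.5 mol% | 0.5 mol% | 0.5 mol% |
| temperature | 85 °C | 120 °C |  |  |
| remark | run made earlier | run made earlier | at 150 °C throughout | at 90 °C until 25 min, from then on at 150 °C |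
| time |  |  | 50 min | 50 min |

| run | time / min | L / % | Z / % |
|---|---|---|---|
| teal | 4.00 | 4.2 | 1.1 |
| teal | 8.00 | 8.4 | 4.8 |
| teal | 15.0 | 12.8 | 6.4 |
| teal | 25.0 | 21.3 | 9.5 |
| teal | 50.0 | 31.2 | 17.2 |
| blue | 2.50 | 10.8 | 7.1 |
| blue | 5.00 | 16.9 | 5.3 |
| blue | 6.00 | 19.7 | 8.4 |
| blue | 10.0 | 28.4 | 8.8 |
| blue | 12.0 | 30.2 | 9.0 |

(readings scatter by 1 percentage point)

* which one finishes higher in share of L in all that became L or Z ("neither" within 2 percentage points) (alder / elm / neither)
* share of L in all that became L or Z, alder
* share of L in all that became L or Z, elm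

- reactions considered so far: J + D -> J + Z; E + J -> X; E <-> D; E + J -> J + L; D + Q -> G
- in a conversion D counts as not yet reacted

What does a cool flask make? In teal, from 15.0 min to 50.0 min, L gains 18 percentage points and Z gains 11 points. That gives a late ratio of 1.70, the L gained per Z gained between two readings (a selectivity factor), and it means a cool share of 63.0%.

What does a hot flask make? In blue, from 5.00 min to 12.0 min, the late ratio reads 3.59, twice teal's, which is a share of 78.2%. But blue is hotter than teal and has more Q, so this reading mixes two changes.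

Which flask stays nearer the hot ratio? A finished share is the mean of the shares along the way, weighted by product made. Alder is at 150 °C throughout, hotter than blue but with less Q, and I put it near 78.2% or above. Elm spends its first 25 min at 90 °C, close to teal's 85 °C, so I put it between 63.0% and 78.2%. My reckoning therefore has alder ahead.

The forecast also says alder, with 73% for alder and 64% for elm; it holds that blue's gain “most likely comes from Q removing D”. Its alder lies below the 78.2% I read in blue.

The flask gives 87.4% for alder and 72.9% for elm, so alder finishes higher, and both stand above the forecast.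

    J + D → J + Z (k = 0.110 M⁻¹ s⁻¹, Ea = 61.0 kJ mol⁻¹)
    E + J → X (k = 4.90 × 10⁻⁴ M⁻¹ s⁻¹, Ea = 79.0 kJ mol⁻¹)
    E ⇌ D (K = 0.970, k = 7.60 × 10⁻⁵ s⁻¹, Ea = 116 kJ mol⁻¹, ΔH = −49.0 kJ mol⁻¹)
    E + J → J + L (k = 0.210 M⁻¹ s⁻¹, Ea = 45.0 kJ mol⁻¹)
    D + Q → G (k = 0.00240 M⁻¹ s⁻¹, Ea = 72.0 kJ mol⁻¹)
    (constants at 90 °C)

Elm ends 9.9 points above the cool share read in teal. Its neighbour, charged with 0.600 equiv of D, takes the same reckoning. L comes from E and Z from D on the same J, so I scale the late ratio with E over D at the charge, and teal's 1.70 becomes 2.84, a cool share of 74.0%. That neighbour finishes at 80.2%, again above its cool share, with Z at 12.3% of the E and D charged.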